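**Plan**
- Retrosynthesis cuts, in order: the two aryl ether C–O bonds to the side chains (giving a bisphenol core and a lactate-derived α-tosyloxy ketone), the C2–aryl bond of the tetrahydrofuran (arylzinc plus anomeric sulfone), the C2–C3 ring bond (lactone closure), and the C4–C5 bond (crotylboration of a vanillin ether).
- Forward: syn-crotylboration joins C4–C5; an ethyl carbonate on O1 brings in C2; titanium-mediated closure C2–C3 gives the γ-lactone; lactol and sulfone follow; aryl transfer completes the ring substituents; the two side chains are attached last.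
- Enabling feature: O1 is the oxygen of a homoallylic benzylic alcohol, so it can carry C2 as a carbonate carbon while C3 and its methyl are still a vinyl group; a titanium–alkene complex at C3=CH2 acylates itself on that carbonate, closes ring O1–C2–C3–C4–C5, and leaves CH2–Ti as the future C3 methyl.
- Stereochemistry: C4/C5 from Brown (Z)-crotylboration; C3 by equilibration of the lactone α-carbon to trans; C2 by aryl delivery to the oxocarbenium face opposite the C4 methyl and C5 aryl; C8 of both side chains from (S)-lactate with inversion; C7 of both by Felkin–Anh reduction.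

Key step: step 4

Assumption: the (Z)-crotylborane made from (−)-Ipc2BOMe (the (+)-α-pinene series) adds to the Si face of the aryl aldehyde, as it does with benzaldehyde; the enantiomeric borane would be taken otherwise.

**Step 1**
Reactants: 1 vanillin
Product: 2 3-methoxy-4-(triisopropylsilyloxy)benzaldehyde
Conditions: TIPSCl, imidazole, DMF, rt
Reagents that add atoms: triisopropylsilyl chloride CC(C)[Si](Cl)(C(C)C)C(C)C
Why: Imidazole-promoted O-silylation of the phenol; the bulky silyl ether should survive the organometallic and basic steps and leave later with fluoride.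

**Step 2**
Reactants: 2 3-methoxy-4-(triisopropylsilyloxy)benzaldehyde; 3 cis-2-butene
Product: 8 (1S,2R)-1-[3-methoxy-4-(triisopropylsilyloxy)phenyl]-2-methylbut-3-en-1-ol, via (Z)-crotylpotassium 4 (not isolated), via potassium crotyl(methoxy)borate 5 (not isolated), via (Z)-crotylborane 6 (not isolated), via borinate ester 7 (not isolated)
Conditions: n-BuLi, KOt-Bu, THF, −78 to −45 °C; (−)-Ipc2BOMe, −78 °C; BF3·OEt2; then 2, −78 °C; NaBO3·4H2O, THF–H2O, rt
Reagents that add atoms: none
Why: Brown crotylboration: the (Z)-crotylborane reacts through a closed Zimmerman–Traxler chair, so the Z geometry should give the syn C4–C5 relationship and the isopinocampheyl groups should select the aldehyde Si face, giving the (1S,2R) alcohol.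

**Step 3**
Reactants: 8 (1S,2R)-1-[3-methoxy-4-(triisopropylsilyloxy)phenyl]-2-methylbut-3-en-1-ol
Product: 9 ethyl (1S,2R)-1-[3-methoxy-4-(triisopropylsilyloxy)phenyl]-2-methylbut-3-en-1-yl carbonate
Conditions: ClCO2Et, pyridine, DMAP (cat.), CH2Cl2, 0 °C
Reagents that add atoms: ethyl chloroformate CCOC(=O)Cl
Why: Acylation of the secondary alcohol places the future C2 on O1 at the carbonate oxidation level, with ethoxide as the later leaving group.

**Step 4**
Reactants: 9 ethyl (1S,2R)-1-[3-methoxy-4-(triisopropylsilyloxy)phenyl]-2-methylbut-3-en-1-yl carbonate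
Product: 13 (3R,4R,5S)-5-[3-methoxy-4-(triisopropylsilyloxy)phenyl]-3,4-dimethyldihydrofuran-2(3H)-one, via titanacyclopropane 10 (not isolated), via titaniomethyl lactone 11 (not isolated), via lactone C3-epimer mixture 12 (not isolated)
Conditions: Ti(OiPr)4 (1.5 equiv), i-PrMgCl (3 equiv), Et2O, −78 to −40 °C; 1 M HCl, 0 °C; then DBU (0.2 equiv), toluene, rt
Reagents that add atoms: none
Why: Ti(OiPr)4 and two equivalents of i-PrMgCl give (η2-propene)Ti(OiPr)2, which exchanges propene for the vinyl group of 9 to form titanacyclopropane 10; its Ti–C3 bond adds to the carbonate carbonyl on O1 and ethoxide leaves, so that C2–C3 is formed and the remaining CH2–Ti bond of 11 becomes the C3 methyl on protonolysis. The closest known reaction type is the titanium alkoxide/Grignard-mediated intramolecular nucleophilic acyl substitution of olefinic carbonates, that is, the first carbon–carbon bond-forming event of an intramolecular Kulinkovich reaction held at the lactone stage. The five-membered lactone ring O1–C2–C3–C4–C5 closes in the 5-exo-trig mode, C3 attacking the carbonyl while the former vinyl CH2 stays outside the ring. C3 is the only new stereocenter: a chair-like transition state with the C4 methyl pseudo-equatorial should favour 3,4-trans, and whatever cis isomer forms is funnelled by DBU through the lactone enolate to the trans isomer, in which the C3 methyl lies on the ring face opposite both the C4 methyl and the C5 aryl group. The step needs chemoselectivity for alkene complexation over direct addition of i-PrMgCl to the carbonate, which fast transmetalation to titanium at −78 °C and the low electrophilicity of a dialkyl carbonate should secure, and regioselectivity for the five-membered ring, which the two-atom tether between the alkene and O1 secures.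

**Step 5**
Reactants: 13 (3R,4R,5S)-5-[3-methoxy-4-(triisopropylsilyloxy)phenyl]-3,4-dimethyldihydrofuran-2(3H)-one
Product: 15 (3R,4R,5S)-5-[3-methoxy-4-(triisopropylsilyloxy)phenyl]-3,4-dimethyltetrahydrofuran-2-ol (anomers), via aluminium lactolate 14 (not isolated)
Conditions: i-Bu2AlH, CH2Cl2, −78 °C; aq. potassium sodium tartrate
Reagents that add atoms: none
Why: Partial reduction of a γ-lactone; the aluminium hemiacetal is stable at −78 °C, so reduction should stop at the lactol.

**Step 6**
Reactants: 15 (3R,4R,5S)-5-[3-methoxy-4-(triisopropylsilyloxy)phenyl]-3,4-dimethyltetrahydrofuran-2-ol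
Product: 16 (3R,4R,5S)-5-[3-methoxy-4-(triisopropylsilyloxy)phenyl]-3,4-dimethyl-2-(phenylsulfonyl)tetrahydrofuran (C2 epimers)
Conditions: PhSO2H, CaCl2, CH2Cl2, rt
Reagents that add atoms: benzenesulfinic acid O=S(O)c1ccccc1
Why: Acid-catalysed exchange of the lactol hydroxyl for sulfinate through the oxocarbenium ion, with CaCl2 as desiccant, should give a stable anomeric sulfone that re-ionizes cleanly under a zinc Lewis acid.

**Step 7**
Reactants: 17 2-(allyloxy)phenol
Product: 18 2-(allyloxy)-4-bromophenol
Conditions: NBS, MeCN, 0 °C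
Reagents that add atoms: N-bromosuccinimide O=C1CCC(=O)N1Br
Why: Electrophilic aromatic bromination para to the free hydroxyl, the stronger director, as with guaiacol.

**Step 8**
Reactants: 18 2-(allyloxy)-4-bromophenol
Product: 19 [2-(allyloxy)-4-bromophenoxy]triisopropylsilane
Conditions: TIPSCl, imidazole, DMF, rt
Reagents that add atoms: triisopropylsilyl chloride CC(C)[Si](Cl)(C(C)C)C(C)C
Why: O-silylation of the phenol; the allyl ether on the neighbouring oxygen cannot migrate and stays to the end.

**Step 9**
Reactants: 16 (3R,4R,5S)-5-[3-methoxy-4-(triisopropylsilyloxy)phenyl]-3,4-dimethyl-2-(phenylsulfonyl)tetrahydrofuran; 19 [2-(allyloxy)-4-bromophenoxy]triisopropylsilane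
Product: 22 (2S,3R,4R,5S)-2-[3-(allyloxy)-4-(triisopropylsilyloxy)phenyl]-5-[3-methoxy-4-(triisopropylsilyloxy)phenyl]-3,4-dimethyltetrahydrofuran, via arylmagnesium bromide 20 (not isolated), via arylzinc bromide 21 (not isolated)
Conditions: 19, Mg, THF, rt; ZnBr2, THF, 0 °C; then 16, THF, rt
Reagents that add atoms: none
Why: Grignard formation and transmetalation to zinc, then zinc-assisted ionization of the anomeric sulfone and aryl transfer to the oxocarbenium ion on the face opposite the C4 methyl and C5 aryl group, which is the face of the C3 methyl, so the new aryl should be 2,3-cis and 2,5-trans (2S); addition of arylzinc reagents to 2-sulfonyl cyclic ethers of this substitution pattern is closely precedented.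

**Step 10**
Reactants: 22 (2S,3R,4R,5S)-2-[3-(allyloxy)-4-(triisopropylsilyloxy)phenyl]-5-[3-methoxy-4-(triisopropylsilyloxy)phenyl]-3,4-dimethyltetrahydrofuran
Product: 23 2-(allyloxy)-4-[(2S,3R,4R,5S)-5-(4-hydroxy-3-methoxyphenyl)-3,4-dimethyltetrahydrofuran-2-yl]phenol
Conditions: Bu4NF, AcOH, THF, 0 °C
Reagents that add atoms: none
Why: Fluoride cleavage of both aryl silyl ethers; the acetic acid buffer keeps the 4-hydroxyphenyl groups protonated so that the benzylic ring carbons are not opened through quinone methides.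

**Step 11**
Reactants: 24 ethyl (S)-lactate
Product: 25 (S)-2-hydroxy-N-methoxy-N-methylpropanamide
Conditions: MeNHOMe·HCl, i-PrMgCl, THF, −20 to 0 °C
Reagents that add atoms: N,O-dimethylhydroxylamine hydrochloride Cl.CNOC
Why: Aminolysis of the ester by the chloromagnesium amide (Weinreb amide formation); the stereocenter is not touched.

**Step 12**
Reactants: 25 (S)-2-hydroxy-N-methoxy-N-methylpropanamide; 26 3,4-dimethoxyphenylmagnesium bromide
Product: 28 (S)-1-(3,4-dimethoxyphenyl)-2-hydroxypropan-1-one, via magnesium hemiaminal 27 (not isolated)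
Conditions: i-PrMgCl (1 equiv), THF, −20 °C; then 26 (1.3 equiv), 0 °C; aq. NH4Cl
Reagents that add atoms: none
Why: Grignard addition to a Weinreb amide; the chelated tetrahedral intermediate prevents over-addition, and the α-center, held as its magnesium alkoxide, should not enolize.

**Step 13**
Reactants: 28 (S)-1-(3,4-dimethoxyphenyl)-2-hydroxypropan-1-one
Product: 29 (S)-1-(3,4-dimethoxyphenyl)-1-oxopropan-2-yl 4-methylbenzenesulfonate
Conditions: TsCl, Et3N, DMAP (cat.), CH2Cl2, 0 °C
Reagents that add atoms: p-toluenesulfonyl chloride Cc1ccc(S(=O)(=O)Cl)cc1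
Why: O-sulfonylation with retention gives an α-keto secondary tosylate activated for SN2 displacement.

**Step 14**
Reactants: 23 2-(allyloxy)-4-[(2S,3R,4R,5S)-5-(4-hydroxy-3-methoxyphenyl)-3,4-dimethyltetrahydrofuran-2-yl]phenol; 29 (S)-1-(3,4-dimethoxyphenyl)-1-oxopropan-2-yl 4-methylbenzenesulfonate
Product: 30 bis-ketone: 3-O-allyl core carrying an (R)-1-(3,4-dimethoxyphenyl)-1-oxopropan-2-yl ether on each 4-oxygen
Conditions: 29 (2.4 equiv), K2CO3, DMF, rt
Reagents that add atoms: none
Why: Double Williamson etherification: each phenoxide displaces the carbonyl-activated tosylate by SN2 with inversion, which should set both C8 centers as R; the mild carbonate base limits enolization.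

**Step 15**
Reactants: 30 bis-ketone
Product: 31 3-O-allyl manassantin B1 (both side chains (1R,2R)-threo)
Conditions: borohydride on a quaternary ammonium polystyrene resin, MeOH, 0 °C
Reagents that add atoms: none
Why: Felkin–Anh reduction of the α-aryloxy ketones by a borohydride without a chelating counter-ion: hydride enters anti to the aryloxy group, which should give the syn (threo) 1R carbinol at both side chains.

**Step 16**
Reactants: 31 3-O-allyl manassantin B1
Product: 32 manassantin B1
Conditions: Pd(PPh3)4 (cat.), morpholine, THF, rt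
Reagents that add atoms: none
Why: Tsuji–Trost deallylation: zerovalent palladium ionizes the aryl allyl ether to a π-allyl complex that morpholine captures, under neutral conditions that should leave the benzylic alcohols and ring ethers untouched.

**Compound list**
1 | vanillin | O=Cc1ccc(O)c(OC)c1 | starting material
2 | 3-methoxy-4-(triisopropylsilyloxy)benzaldehyde | O=Cc1ccc(O[Si](C(C)C)(C(C)C)C(C)C)c(OC)c1 | intermediate
3 | cis-2-butene | C/C=C\C | starting material
4 | (Z)-crotylpotassium | C/C=C\C[K] | intermediate (not isolated)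
5 | potassium (Z)-crotyl(methoxy)bis(isopinocampheyl)borate | [K+].C/C=C\C[B-](OC)([C@@H]1C[C@@H]2C[C@H]([C@H]1C)C2(C)C)[C@@H]1C[C@@H]2C[C@H]([C@H]1C)C2(C)C | intermediate (not isolated)
6 | (Z)-crotylbis(isopinocampheyl)borane | C/C=C\CB([C@@H]1C[C@@H]2C[C@H]([C@H]1C)C2(C)C)[C@@H]1C[C@@H]2C[C@H]([C@H]1C)C2(C)C | intermediate (not isolated)
7 | bis(isopinocampheyl)borinate ester of 8 | B([C@@H]1C[C@@H]2C[C@H]([C@H]1C)C2(C)C)([C@@H]1C[C@@H]2C[C@H]([C@H]1C)C2(C)C)O[C@H](c1ccc(O[Si](C(C)C)(C(C)C)C(C)C)c(OC)c1)[C@H](C)C=C | intermediate (not isolated)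
8 | (1S,2R)-1-[3-methoxy-4-(triisopropylsilyloxy)phenyl]-2-methylbut-3-en-1-ol | O[C@H](c1ccc(O[Si](C(C)C)(C(C)C)C(C)C)c(OC)c1)[C@H](C)C=C | intermediate
9 | ethyl (1S,2R)-1-[3-methoxy-4-(triisopropylsilyloxy)phenyl]-2-methylbut-3-en-1-yl carbonate | CCOC(=O)O[C@H](c1ccc(O[Si](C(C)C)(C(C)C)C(C)C)c(OC)c1)[C@H](C)C=C | intermediate
10 | titanacyclopropane of 9 (diisopropoxytitanium bound to C3 and the terminal CH2) | CCOC(=O)O[C@H](c1ccc(O[Si](C(C)C)(C(C)C)C(C)C)c(OC)c1)[C@H](C)C1C[Ti]1(OC(C)C)OC(C)C | intermediate (not isolated)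
11 | 3-(titaniomethyl) lactone (CH2–Ti(OEt)(OiPr)2 on C3) | O=C1O[C@H](c2ccc(O[Si](C(C)C)(C(C)C)C(C)C)c(OC)c2)[C@H](C)C1C[Ti](OCC)(OC(C)C)OC(C)C | intermediate (not isolated)
12 | (4R,5S)-5-aryl-3,4-dimethyldihydrofuran-2(3H)-one, C3-epimer mixture | O=C1O[C@H](c2ccc(O[Si](C(C)C)(C(C)C)C(C)C)c(OC)c2)[C@H](C)C1C | intermediate (not isolated)
13 | (3R,4R,5S)-5-[3-methoxy-4-(triisopropylsilyloxy)phenyl]-3,4-dimethyldihydrofuran-2(3H)-one | O=C1O[C@H](c2ccc(O[Si](C(C)C)(C(C)C)C(C)C)c(OC)c2)[C@H](C)[C@H]1C | intermediate
14 | diisobutylaluminium lactolate of 15 | CC(C)C[Al](CC(C)C)OC1O[C@H](c2ccc(O[Si](C(C)C)(C(C)C)C(C)C)c(OC)c2)[C@H](C)[C@H]1C | intermediate (not isolated)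
15 | (3R,4R,5S)-5-[3-methoxy-4-(triisopropylsilyloxy)phenyl]-3,4-dimethyltetrahydrofuran-2-ol (anomers) | OC1O[C@H](c2ccc(O[Si](C(C)C)(C(C)C)C(C)C)c(OC)c2)[C@H](C)[C@H]1C | intermediate
16 | (3R,4R,5S)-5-[3-methoxy-4-(triisopropylsilyloxy)phenyl]-3,4-dimethyl-2-(phenylsulfonyl)tetrahydrofuran (C2 epimers) | O=S(=O)(c1ccccc1)C1O[C@H](c2ccc(O[Si](C(C)C)(C(C)C)C(C)C)c(OC)c2)[C@H](C)[C@H]1C | intermediate
17 | 2-(allyloxy)phenol | C=CCOc1ccccc1O | starting material
18 | 2-(allyloxy)-4-bromophenol | C=CCOc1cc(Br)ccc1O | intermediate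
19 | [2-(allyloxy)-4-bromophenoxy]triisopropylsilane | C=CCOc1cc(Br)ccc1O[Si](C(C)C)(C(C)C)C(C)C | intermediate
20 | [3-(allyloxy)-4-(triisopropylsilyloxy)phenyl]magnesium bromide | C=CCOc1cc([Mg]Br)ccc1O[Si](C(C)C)(C(C)C)C(C)C | intermediate (not isolated)
21 | [3-(allyloxy)-4-(triisopropylsilyloxy)phenyl]zinc bromide | C=CCOc1cc([Zn]Br)ccc1O[Si](C(C)C)(C(C)C)C(C)C | intermediate (not isolated)
22 | (2S,3R,4R,5S)-2-[3-(allyloxy)-4-(triisopropylsilyloxy)phenyl]-5-[3-methoxy-4-(triisopropylsilyloxy)phenyl]-3,4-dimethyltetrahydrofuran | C=CCOc1cc([C@H]2O[C@H](c3ccc(O[Si](C(C)C)(C(C)C)C(C)C)c(OC)c3)[C@H](C)[C@H]2C)ccc1O[Si](C(C)C)(C(C)C)C(C)C | intermediate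
23 | 2-(allyloxy)-4-[(2S,3R,4R,5S)-5-(4-hydroxy-3-methoxyphenyl)-3,4-dimethyltetrahydrofuran-2-yl]phenol | C=CCOc1cc([C@H]2O[C@H](c3ccc(O)c(OC)c3)[C@H](C)[C@H]2C)ccc1O | intermediate
24 | ethyl (S)-lactate | CCOC(=O)[C@H](C)O | starting material
25 | (S)-2-hydroxy-N-methoxy-N-methylpropanamide | C[C@H](O)C(=O)N(C)OC | intermediate
26 | 3,4-dimethoxyphenylmagnesium bromide | COc1ccc([Mg]Br)cc1OC | starting material
27 | magnesium hemiaminal (tetrahedral adduct of 25 and 26) | C[C@H](O[Mg]Cl)C(O[Mg]Br)(N(C)OC)c1ccc(OC)c(OC)c1 | intermediate (not isolated)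
28 | (S)-1-(3,4-dimethoxyphenyl)-2-hydroxypropan-1-one | C[C@H](O)C(=O)c1ccc(OC)c(OC)c1 | intermediate
29 | (S)-1-(3,4-dimethoxyphenyl)-1-oxopropan-2-yl 4-methylbenzenesulfonate | C[C@H](OS(=O)(=O)c1ccc(C)cc1)C(=O)c1ccc(OC)c(OC)c1 | intermediate
30 | bis-ketone: (2S,3R,4R,5S)-core with 3-O-allyl and an (R)-1-(3,4-dimethoxyphenyl)-1-oxopropan-2-yl ether on each 4-oxygen | C=CCOc1cc([C@H]2O[C@H](c3ccc(O[C@H](C)C(=O)c4ccc(OC)c(OC)c4)c(OC)c3)[C@H](C)[C@H]2C)ccc1O[C@H](C)C(=O)c1ccc(OC)c(OC)c1 | intermediate
31 | 3-O-allyl manassantin B1 (both side chains (1R,2R)) | C=CCOc1cc([C@H]2O[C@H](c3ccc(O[C@H](C)[C@H](O)c4ccc(OC)c(OC)c4)c(OC)c3)[C@H](C)[C@H]2C)ccc1O[C@H](C)[C@H](O)c1ccc(OC)c(OC)c1 | intermediate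
32 | manassantin B1 | COc1ccc([C@@H](O)[C@@H](C)Oc2ccc([C@H]3O[C@H](c4ccc(O[C@H](C)[C@H](O)c5ccc(OC)c(OC)c5)c(OC)c4)[C@H](C)[C@H]3C)cc2O)cc1OC | target

**Step count**
Total: 16 steps. Longest linear sequence: 11 steps (steps 1–6, 9, 10, 14, 15, 16).

**Three steps most likely to fail**

Step 4. The α-branched vinyl group may fail to displace propene from titanium, the Grignard reagent may add directly to the carbonate, the secondary benzylic carbonate may ionize on the Lewis-acidic metals, or the CH2–Ti bond may add on to the new lactone carbonyl. Fallback, setting out from 9: the alkene is first turned into a secondary bromide at C3 by cobalt-mediated hydrogen-atom-transfer hydrobromination (Co(acac)2, t-BuOOH, Et3SiH, TsBr), giving ethyl (1S,2S)-3-bromo-1-[3-methoxy-4-(triisopropylsilyloxy)phenyl]-2-methylbutyl carbonate F1 as a mixture of C3 epimers. SmI2 with HMPA in THF then makes the C3 organosamarium, which attacks the carbonate on O1 in an intramolecular acyl substitution and closes the same C2–C3 bond. The route is rejoined at 12, and the DBU equilibration of step 4 gives 13.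

Step 14. Configuration may be lost by enolization of the α-tosyloxy ketone or of the α-aryloxy ketone products under base, the second alkylation of the hindered ortho-substituted phenoxide may stall, and the benzylic ring carbons may epimerize through quinone methide formation from the free phenoxides. Fallback, setting out from 23: Mitsunobu etherification (PPh3, DIAD, THF, 0 °C) with ethyl (S)-lactate 24 under neutral conditions, with inversion, gives the bis[(R)-2-aryloxypropanoate] diethyl ester F2. Aminolysis with MeNHOMe·HCl and i-PrMgCl gives the bis(N-methoxy-N-methylamide) F3. Addition of 3,4-dimethoxyphenylmagnesium bromide 26 returns to the route at 30.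

Step 15. Facial selectivity under substrate control may be insufficient at one or both ketones, giving threo/erythro mixtures that are hard to separate. Fallback, setting out from 30: the source of stereocontrol is moved from the substrate to the reagent by a Corey–Bakshi–Shibata reduction (the (R)-configured B-methyl oxazaborolidine, BH3·SMe2, THF, −20 °C). With the aryl group as the large substituent this should deliver hydride to the face that gives the 1R carbinols, independent of the neighbouring aryloxy center, and it returns to the route at 31 without new compounds.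

**Further compounds**
F1 | step 4 | ethyl (1S,2S)-3-bromo-1-[3-methoxy-4-(triisopropylsilyloxy)phenyl]-2-methylbutyl carbonate (C3 epimers) | CCOC(=O)O[C@H](c1ccc(O[Si](C(C)C)(C(C)C)C(C)C)c(OC)c1)[C@H](C)C(C)Br
F2 | step 14 | diethyl ester: (2S,3R,4R,5S)-core with 3-O-allyl and an (R)-1-ethoxy-1-oxopropan-2-yl ether on each 4-oxygen | C=CCOc1cc([C@H]2O[C@H](c3ccc(O[C@H](C)C(=O)OCC)c(OC)c3)[C@H](C)[C@H]2C)ccc1O[C@H](C)C(=O)OCC
F3 | step 14 | bis(N-methoxy-N-methylamide) corresponding to F2 | C=CCOc1cc([C@H]2O[C@H](c3ccc(O[C@H](C)C(=O)N(C)OC)c(OC)c3)[C@H](C)[C@H]2C)ccc1O[C@H](C)C(=O)N(C)OC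
F0 | step 15 | none | none
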